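**Proposed total synthesis of CNP0331360.0 (5,7,4'-trihydroxy-2'-methoxy-6,8,3'-triprenylisoflavone) by biomimetic Claisen folding of a triketo ester**

Abbreviations used throughout: prenyl = 3-methylbut-2-en-1-yl; MOM = methoxymethyl; Ar = 2-methoxy-4-(methoxymethoxy)-3-(3-methylbut-2-en-1-yl)phenyl.

## Analysis of the target

The target is an isoflavone, C31H36O6: a 4H-chromen-4-one (rings A and C) carrying benzene ring B at C3. It has no stereocentre, and the three prenyl double bonds are trisubstituted with geminal methyl groups, so no alkene geometry has to be controlled. Ring A is fully substituted: hydroxyls at C5 and C7, prenyl groups at C6 and C8, the ring oxygen O1 on C8a and the carbonyl carbon C4 on C4a. Ring B has four contiguous substituents: the chromone at C1', methoxy at C2', prenyl at C3' and hydroxyl at C4'. The sensitive elements are the electron-rich prenyl alkenes that sit next to free phenols (acid closes them to 2,2-dimethylchromans; oxidants, electrophilic halogen and hydrogenation attack them) and the air-sensitive polyphenolates formed in base. The difficulties are three: placing two C-prenyl groups on ring A without O-alkylation or over-alkylation, telling apart the two ring B oxygens (methyl on O2', free O4') around the prenyl between them, and finding a protecting group for O4' whose removal the prenyl groups survive. The plan rests on ring A: oxygen sits on the alternate carbons C5, C7 and C8a and the acyl carbon C4 on C4a, so ring A is an acylated phloroglucinol, the pattern left by three acetate units added to an arylacetyl starter that supplies C3, C4 and ring B. C4a, C5, C6, C7, C8 and C8a can therefore be traced to six consecutive carbons of a 3,5,7-trioxooctanoate that closes through one bond, C4a–C8a, and C6 and C8 are equivalent in the resulting trihydroxyphenyl ketone.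

## Retrosynthetic reasoning

**20 to 19.** No skeletal bond is cut. The O4' hydroxyl is carried as its MOM ether in 19 because this acetal withstands every strongly basic step of the route; it is removed last with mild acid.

**19 to 17.** O1–C2 and C2–C3 are cut. C2 is an unsubstituted CH, so it can come from a one-carbon donor at the formate oxidation level, inserted between the benzylic carbon of deoxybenzoin 17 and an ortho hydroxyl. The cut is made here because ring A of 17 is symmetric: either ortho hydroxyl closes to the same chromone. The forward reaction must condense at the benzylic CH2 (through enaminone 18) and then close ring C by addition–elimination.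

**17 to 16 and 2.** The C6–CH2 and C8–CH2 bonds are cut. In 16 the two free ring carbons are equivalent and each lies between two phenolic oxygens, so they are the nucleophilic carbons of the phenoxide and can be alkylated twice with 2. Doing this before ring C closure uses the symmetry and the full nucleophilicity of the acylphloroglucinol.

**16 to 15 (key disconnection).** The C4a–C8a bond is cut and ring A opens to the linear triketo ester 15. This removes a hexasubstituted benzene from the problem and replaces it by an open chain. The forward reaction must make the carbon between the two ketones next to the arylacetyl end attack the ester carbonyl and must avoid the aldol alternative.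

**15 to 13.** The β-keto ester end of 15 is masked as the dioxinone of 13. A free triketo ester is too labile to carry through chain assembly, whereas the dioxinone keeps the ester carbonyl and one ketone latent. Thermal cycloreversion gives acylketene 14, which the alcohol traps.

**13 to 8 and 11.** The bond between the arylacetyl carbonyl carbon and the adjoining methylene is cut; it is the future C4–C4a bond. The terminal carbanion of the dianion of 11 is acylated by acid 8, activated as acyl imidazole 12. This joins ring B and the complete chain in one convergent step.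

**11 to 9 and 10.** The ketone side chain of 11 comes from acetylation of the dienolate of 9 at its methyl carbon with 10.

**8 to 7 to 5.** The bond between the benzylic carbon and the carboxyl carbon (the future C3–C4) is cut. Aldehyde 5 is homologated by one carbon to nitrile 7 through the formamide 6, and 7 is hydrolysed to 8. This route avoids a benzylic halide, which would be unstable on so electron-rich a ring.

**5 to 4 to 3 to 1 and 2.** The O–methyl bond, the O–MOM bond and the C3–prenyl bond are cut in that order. The hydrogen bond between the 2-hydroxyl and the aldehyde differentiates the two oxygens: the free 4-hydroxyl of 3 is protected first (4), the chelated one is methylated second (5). The prenyl group enters first, by C-alkylation of 1 with 2 at the carbon between the two oxygens.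

## Alternatives that were turned down

**Alternative 1:** All three aryl–CH2 bonds of the prenyl groups (at C6, C8 and C3') are cut at once, leading back to the triiodide A2.
- Forward key step: a threefold Stille coupling of A2 with tributyl(prenyl)stannane A3 under zerovalent palladium catalysis, Pd(PPh3)4, with fluoride activation. It gives A1, the 7,4'-bis-MOM ether of 20. No ring is closed.
- For it: the positions of the prenyl groups are fixed by the iodine atoms, so neither O-alkylation nor geminal over-alkylation of ring A can occur. On this point it is stronger than the chosen route. Three C–C bonds are also made in the last skeletal step.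
- Against it: A2 has to be built first. Its ring B iodine lies between two oxygens, and the two ring A iodines must be introduced on a 5-hydroxychromone. Each of the three C–I bonds is flanked by two ortho substituents. Allyl-type stannanes transmetalate through allyl–palladium species that can deliver the 1,1-dimethylallyl isomer, and any such error or any hydrodeiodination at one of three sites spoils the product. Stoichiometric tin is needed.
- Comparison: the chosen route makes only two late C–C bonds, on a symmetric and strongly nucleophilic ring with an inexpensive halide, and sets the third prenyl on a simple aldehyde. It gives up the positional certainty of the iodides and offers the symmetry of 16 in its place.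

**Alternative 2:** Ring B is dismantled into the chromon-3-yl diazo enone A5 and the prenyl-bearing siloxyalkyne A6, cutting C1'–C2', C2'–C3' and C4'–C5'.
- Forward key step: irradiation of A5 triggers a Wolff rearrangement. The ketene so formed adds A6 in a [2+2] manner, and four-electron ring opening, six-electron ring closure and tautomerisation give the phenol A4, with free 2'-hydroxyl, 3'-prenyl and 4'-silyl ether.
- For it: the contiguous 2'-oxygen, 3'-prenyl, 4'-oxygen pattern is set with complete regiocontrol, and the two oxygens emerge already differentiated. Here it is stronger than the chosen route, whose ring B depends on a moderately selective aqueous C-prenylation.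
- Against it: ring B is a simple resorcinol unit that can be bought as 1, so building it anew gains little. A5 needs a fully elaborated 6,8-diprenylchromone carrying a dienyl diazo ketone, so the ring A prenylation problem is still to be solved and a long linear sequence precedes the key step. The chromone is itself a chromophore and an enone, so competing photochemistry and cycloaddition at C2=C3 are plausible. The 2'-hydroxyl still has to be methylated between two bulky neighbours.
- Comparison: the chosen route constructs the ring that is hard to substitute (ring A) and buys the easy one; it is shorter by several steps.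

**Alternative 3:** O1–C8a and C4–C4a are cut, leading back to the fully substituted silyl triflate A8 and arylacetic acid 8, which the chosen route also prepares.
- Forward key step: fluoride generates the C4a≡C8a aryne from A8. The carboxylate of 8 adds through oxygen at C8a, the aryl anion at C4a attacks the neighbouring ester carbonyl, and the four-membered intermediate opens to the ortho-hydroxyaryl ketone A7, which carries all three prenyl groups.
- For it: it is highly convergent, and the regiochemistry should be correct, since the nucleophile adds to the aryne carbon remote from the C5 alkoxy group. A7 needs only the one-carbon insertion and deprotection, so the late double C-prenylation of the chosen route is avoided; on that point it is stronger.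
- Against it: A8 is a hexasubstituted benzene whose preparation (two prenyls, two protected oxygens, adjacent silyl and triflate) would take longer than the whole chosen sequence to 16. The aryne is hindered on both sides. Three prenyl groups offer allylic hydrogens for ene reactions with the aryne, and the acidic benzylic position of 8 can compete as a carbon nucleophile.
- Comparison: the chosen route obtains the same substitution pattern by folding an open chain, in which no crowded aromatic substitution is needed, and pays for this with a less certain prenylation step.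

Key step: step 9

Assumption: enolates, phenoxides and organolithium species formed by deprotonation are treated as ionised forms of the numbered compounds and carry no number of their own.

## Route

Step 1
Reactants: 1 2,4-dihydroxybenzaldehyde; 2 prenyl bromide (1-bromo-3-methylbut-2-ene)
Product: 3 2,4-dihydroxy-3-(3-methylbut-2-en-1-yl)benzaldehyde
Conditions: KOH (2 equiv), H2O, 0 °C to rt, argon
Reagents that add atoms: none
Why: Direct C-alkylation of a phenoxide in water, where hydrogen bonding shields the oxygens and the carbon between the two oxygens (C3) is the most electron-rich site; the 5-prenyl and O-prenyl isomers would be removed by chromatography.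

Step 2
Reactants: 3 2,4-dihydroxy-3-(3-methylbut-2-en-1-yl)benzaldehyde
Product: 4 2-hydroxy-4-(methoxymethoxy)-3-(3-methylbut-2-en-1-yl)benzaldehyde
Conditions: MOMCl (1.1 equiv), K2CO3, acetone, 0 °C to rt
Reagents that add atoms: chloromethyl methyl ether, COCCl
Why: Williamson-type etherification; the 2-hydroxyl is held in a hydrogen bond to the aldehyde and is flanked by the prenyl group, so the more acidic and accessible 4-hydroxyl should react selectively.

Step 3
Reactants: 4 2-hydroxy-4-(methoxymethoxy)-3-(3-methylbut-2-en-1-yl)benzaldehyde
Product: 5 2-methoxy-4-(methoxymethoxy)-3-(3-methylbut-2-en-1-yl)benzaldehyde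
Conditions: MeI, K2CO3, DMF, 40 °C
Reagents that add atoms: iodomethane, CI
Why: Williamson O-methylation of the only remaining phenol; the polar aprotic solvent breaks the chelate, and neither the MOM ether nor the prenyl group reacts.

Step 4
Reactants: 5 2-methoxy-4-(methoxymethoxy)-3-(3-methylbut-2-en-1-yl)benzaldehyde
Product: 7 2-Ar-acetonitrile, via vinyl formamide 6 (not isolated)
Conditions: TosMIC (1.3 equiv), KOtBu (2.5 equiv), DME, −50 to −30 °C; then MeOH, reflux
Reagents that add atoms: p-toluenesulfonylmethyl isocyanide (TosMIC), [C-]#[N+]CS(=O)(=O)c1ccc(C)cc1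
Why: van Leusen reductive cyanation: the TosMIC anion adds to the aldehyde, the oxazoline opens to N-(1-tosylvinyl)formamide 6, and methanolysis removes the formyl group and sulfinate to leave the homologous nitrile. The conditions are basic throughout, so the MOM ether is safe and no benzylic halide is needed.

Step 5
Reactants: 7 2-Ar-acetonitrile
Product: 8 2-Ar-acetic acid
Conditions: KOH, EtOH/H2O, reflux; then 1 M HCl to pH 3, 0 °C
Reagents that add atoms: potassium hydroxide, [K+].[OH-]; water, O
Why: Alkaline nitrile hydrolysis by way of the amide; MOM ether and prenyl group are base-stable, and the brief cold acidification to liberate the acid should not cleave the acetal.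

Step 6
Reactants: 9 2,2,6-trimethyl-4H-1,3-dioxin-4-one; 10 acetyl chloride
Product: 11 2,2-dimethyl-6-(2-oxopropyl)-4H-1,3-dioxin-4-one
Conditions: 9 (2 equiv), LiN(SiMe3)2 (2 equiv), THF, −78 °C; then 10 (1 equiv); aq NH4Cl
Reagents that add atoms: none
Why: Vinylogous Claisen acylation: deprotonation of the 6-methyl group gives the lithium dienolate, which is acylated at the exocyclic carbon. The dienolate is used in twofold amount because 11 is more acidic than 9 and consumes one equivalent.

Step 7
Reactants: 8 2-Ar-acetic acid; 11 2,2-dimethyl-6-(2-oxopropyl)-4H-1,3-dioxin-4-one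
Product: 13 6-(5-Ar-2,4-dioxopentyl)-2,2-dimethyl-4H-1,3-dioxin-4-one, via acyl imidazole 12 (not isolated)
Conditions: 8, 1,1'-carbonyldiimidazole (CDI), THF, rt; separately 11 (3 equiv), LiN(iPr)2 (6 equiv), THF, −78 °C; add 12, −78 to −40 °C; aq NH4Cl
Reagents that add atoms: none
Why: Claisen acylation of a 1,3-dicarbonyl dianion at its terminal, most reactive carbanion by an acyl imidazole, forming the future C4–C4a bond. Excess dianion is used because the product and the liberated imidazole each consume one equivalent, and the low temperature favours acyl transfer over deprotonation of the benzylic CH2 of 12.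

Step 8
Reactants: 13 6-(5-Ar-2,4-dioxopentyl)-2,2-dimethyl-4H-1,3-dioxin-4-one
Product: 15 methyl 8-Ar-3,5,7-trioxooctanoate, via acylketene 14 (not isolated)
Conditions: MeOH (20 equiv), PhMe, 110 °C, sealed tube; concentrate, use crude
Reagents that add atoms: methanol, CO
Why: Thermal retro-[4+2] cycloreversion of the dioxinone releases acetone and acylketene 14, which excess methanol traps as the β-keto methyl ester faster than the ketene can lactonise. The conditions are neutral, so 15 should survive if it is not exposed to silica or base before step 9.

Step 9
Reactants: 15 methyl 8-Ar-3,5,7-trioxooctanoate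
Product: 16 2-Ar-1-(2,4,6-trihydroxyphenyl)ethan-1-one
Conditions: Mg(OMe)2 (4 equiv), MeOH, 65 °C, argon; then cold 0.5 M HCl
Reagents that add atoms: none
Why: Mg(OMe)2 converts 15 into a magnesium-chelated polyenolate, and the carbon between the C5 and C7 ketones of the chain (the future C4a) attacks the methyl ester carbonyl (the future C8a). This is an intramolecular Claisen (Dieckmann-type) acyl substitution, the laboratory counterpart of the chalcone-synthase folding of a tetraketide, and the closest known reaction type is the base-mediated cyclisation of 3,5,7-triketo esters to acylphloroglucinols. Ring A closes in the 6-exo-trig mode, since the ester C=O that is attacked lies outside the ring being formed. Collapse of the tetrahedral intermediate with loss of methoxide gives a 2-acylcyclohexane-1,3,5-trione that aromatises by threefold enolisation, which makes the step irreversible. No stereocentre is formed. The step needs Claisen closure to win over aldol closure of the ester-side methylene onto the C7 ketone (which would lead to a resorcylate) and over lactonisation to a 4-hydroxy-2-pyrone: magnesium chelation of the diketone units lowers the electrophilicity of the ketones, anhydrous methoxide keeps aldol addition reversible and withholds its dehydration, and methanolysis of any pyrone returns 15. The benzylic CH2 of the arylacetyl end is activated by one carbonyl only and is not ionised in this medium, so the aldol path through that carbon should not arise. MOM ether and prenyl group are inert to methoxide, and the cold dilute acid of the work-up only breaks the magnesium chelate.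

Step 10
Reactants: 16 2-Ar-1-(2,4,6-trihydroxyphenyl)ethan-1-one; 2 prenyl bromide
Product: 17 2-Ar-1-[2,4,6-trihydroxy-3,5-bis(3-methylbut-2-en-1-yl)phenyl]ethan-1-one
Conditions: 2 (2.2 equiv), 10% aq KOH, 0 °C to rt, argon
Reagents that add atoms: none
Why: Base-mediated C-prenylation of an acylphloroglucinol: the polyphenoxide reacts at its two equivalent free ring carbons, each flanked by two oxygens, and water disfavours O-alkylation. The product is symmetric, mono-prenylated material can be resubmitted, and the benzylic CH2 is far less acidic than the phenols and stays untouched.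

Step 11
Reactants: 17 2-Ar-1-[2,4,6-trihydroxy-3,5-bis(3-methylbut-2-en-1-yl)phenyl]ethan-1-one
Product: 19 5,7-dihydroxy-3-Ar-6,8-bis(3-methylbut-2-en-1-yl)-4H-chromen-4-one, via enaminone 18 (not isolated)
Conditions: Me2NCH(OMe)2 (2 equiv), THF, 65 °C
Reagents that add atoms: N,N-dimethylformamide dimethyl acetal, COC(OC)N(C)C
Why: Deoxybenzoin route to isoflavones: the amide acetal condenses at the benzylic CH2 to enaminone 18, and an ortho hydroxyl adds to the enamine carbon with loss of dimethylamine to close ring C. The two ortho hydroxyls of 17 are equivalent, so only one chromone can form; a small excess of reagent and moderate temperature limit O-methylation of the phenols.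

Step 12
Reactants: 19 5,7-dihydroxy-3-Ar-6,8-bis(3-methylbut-2-en-1-yl)-4H-chromen-4-one
Product: 20 5,7-dihydroxy-3-[4-hydroxy-2-methoxy-3-(3-methylbut-2-en-1-yl)phenyl]-6,8-bis(3-methylbut-2-en-1-yl)-4H-chromen-4-one (CNP0331360.0)
Conditions: HCl (1 M in MeOH), 40 °C
Reagents that add atoms: none
Why: Acid-catalysed transacetalisation of the aryl MOM ether to the phenol and dimethoxymethane; dilute acid in methanol at mild temperature is chosen so that acetal cleavage outpaces addition of the phenols across the prenyl double bonds.

## Compound list

1 | 2,4-dihydroxybenzaldehyde | O=Cc1ccc(O)cc1O | starting material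
2 | prenyl bromide (1-bromo-3-methylbut-2-ene) | CC(C)=CCBr | starting material
3 | 2,4-dihydroxy-3-(3-methylbut-2-en-1-yl)benzaldehyde | O=Cc1ccc(O)c(CC=C(C)C)c1O | intermediate
4 | 2-hydroxy-4-(methoxymethoxy)-3-(3-methylbut-2-en-1-yl)benzaldehyde | O=Cc1ccc(OCOC)c(CC=C(C)C)c1O | intermediate
5 | 2-methoxy-4-(methoxymethoxy)-3-(3-methylbut-2-en-1-yl)benzaldehyde | O=Cc1ccc(OCOC)c(CC=C(C)C)c1OC | intermediate
6 | N-{2-[2-methoxy-4-(methoxymethoxy)-3-(3-methylbut-2-en-1-yl)phenyl]-1-(4-methylbenzenesulfonyl)ethenyl}formamide (alkene geometry not controlled, not isolated) | O=CNC(=Cc1ccc(OCOC)c(CC=C(C)C)c1OC)S(=O)(=O)c1ccc(C)cc1 | intermediate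
7 | 2-[2-methoxy-4-(methoxymethoxy)-3-(3-methylbut-2-en-1-yl)phenyl]acetonitrile | N#CCc1ccc(OCOC)c(CC=C(C)C)c1OC | intermediate
8 | 2-[2-methoxy-4-(methoxymethoxy)-3-(3-methylbut-2-en-1-yl)phenyl]acetic acid | OC(=O)Cc1ccc(OCOC)c(CC=C(C)C)c1OC | intermediate
9 | 2,2,6-trimethyl-4H-1,3-dioxin-4-one | CC1=CC(=O)OC(C)(C)O1 | starting material
10 | acetyl chloride | CC(=O)Cl | starting material
11 | 2,2-dimethyl-6-(2-oxopropyl)-4H-1,3-dioxin-4-one | CC(=O)CC1=CC(=O)OC(C)(C)O1 | intermediate
12 | 1-(1H-imidazol-1-yl)-2-[2-methoxy-4-(methoxymethoxy)-3-(3-methylbut-2-en-1-yl)phenyl]ethan-1-one (not isolated) | COc1c(CC(=O)n2ccnc2)ccc(OCOC)c1CC=C(C)C | intermediate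
13 | 6-{5-[2-methoxy-4-(methoxymethoxy)-3-(3-methylbut-2-en-1-yl)phenyl]-2,4-dioxopentyl}-2,2-dimethyl-4H-1,3-dioxin-4-one | COc1c(CC(=O)CC(=O)CC2=CC(=O)OC(C)(C)O2)ccc(OCOC)c1CC=C(C)C | intermediate
14 | 8-[2-methoxy-4-(methoxymethoxy)-3-(3-methylbut-2-en-1-yl)phenyl]oct-1-ene-1,3,5,7-tetraone (acylketene, not isolated) | O=C=CC(=O)CC(=O)CC(=O)Cc1ccc(OCOC)c(CC=C(C)C)c1OC | intermediate
15 | methyl 8-[2-methoxy-4-(methoxymethoxy)-3-(3-methylbut-2-en-1-yl)phenyl]-3,5,7-trioxooctanoate | COC(=O)CC(=O)CC(=O)CC(=O)Cc1ccc(OCOC)c(CC=C(C)C)c1OC | intermediate
16 | 2-[2-methoxy-4-(methoxymethoxy)-3-(3-methylbut-2-en-1-yl)phenyl]-1-(2,4,6-trihydroxyphenyl)ethan-1-one | COc1c(CC(=O)c2c(O)cc(O)cc2O)ccc(OCOC)c1CC=C(C)C | intermediate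
17 | 2-[2-methoxy-4-(methoxymethoxy)-3-(3-methylbut-2-en-1-yl)phenyl]-1-[2,4,6-trihydroxy-3,5-bis(3-methylbut-2-en-1-yl)phenyl]ethan-1-one | COc1c(CC(=O)c2c(O)c(CC=C(C)C)c(O)c(CC=C(C)C)c2O)ccc(OCOC)c1CC=C(C)C | intermediate
18 | 3-(dimethylamino)-2-[2-methoxy-4-(methoxymethoxy)-3-(3-methylbut-2-en-1-yl)phenyl]-1-[2,4,6-trihydroxy-3,5-bis(3-methylbut-2-en-1-yl)phenyl]prop-2-en-1-one (alkene geometry not controlled, not isolated) | CN(C)C=C(c1ccc(OCOC)c(CC=C(C)C)c1OC)C(=O)c1c(O)c(CC=C(C)C)c(O)c(CC=C(C)C)c1O | intermediate
19 | 5,7-dihydroxy-3-[2-methoxy-4-(methoxymethoxy)-3-(3-methylbut-2-en-1-yl)phenyl]-6,8-bis(3-methylbut-2-en-1-yl)-4H-chromen-4-one | COc1c(-c2coc3c(CC=C(C)C)c(O)c(CC=C(C)C)c(O)c3c2=O)ccc(OCOC)c1CC=C(C)C | intermediate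
20 | 5,7-dihydroxy-3-[4-hydroxy-2-methoxy-3-(3-methylbut-2-en-1-yl)phenyl]-6,8-bis(3-methylbut-2-en-1-yl)-4H-chromen-4-one | COc1c(-c2coc3c(CC=C(C)C)c(O)c(CC=C(C)C)c(O)c3c2=O)ccc(O)c1CC=C(C)C | target

## Step count and least certain steps

Total step count: 12. Longest linear sequence: 11 steps (steps 1 to 5 and 7 to 12, from 1); step 6 is a one-step side branch.

**Step 9 (key step).** The most likely failure is closure in the wrong mode: aldol attack of the ester-side methylene on the C7 ketone followed by dehydration, or O-acylation to a pyrone. Both are low-barrier reactions of the same polyenolate, and 15 may already begin to cyclise uncontrolled during step 8 or on contact with silica.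
Fallback: ring A is taken from a preformed aromatic; the detour sets out from nitrile 7 and comes back at 16.
- Reduction of 7 with iBu2AlH (toluene, −78 °C) and buffered hydrolysis of the aluminium imine would give 2-[2-methoxy-4-(methoxymethoxy)-3-prenylphenyl]acetaldehyde F1.
- Phloroglucinol is O-allylated (allyl bromide, K2CO3, DMF) to 1,3,5-tris(allyloxy)benzene F2 and brominated with N-bromosuccinimide to 2-bromo-1,3,5-tris(allyloxy)benzene F3.
- Bromine–lithium exchange (n-BuLi, THF, −78 °C), transmetalation with anhydrous CeCl3 to suppress enolisation of the aldehyde, and addition to F1 should give the racemic carbinol 2-Ar-1-[2,4,6-tris(allyloxy)phenyl]ethan-1-ol F4.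
- Dess–Martin periodinane would oxidise F4 to the ketone 2-Ar-1-[2,4,6-tris(allyloxy)phenyl]ethan-1-one F5.
- Allyl transfer to morpholine, catalysed by Pd(PPh3)4, then frees the three phenols and gives 16 with the MOM ether and the prenyl group untouched.

**Step 7.** Proton transfer may outrun acylation: the dianion is a strong base, the acyl imidazole 12 carries an acidic benzylic CH2, and the product consumes further dianion, so conversion may stall or O-acylation may intrude.
Fallback: an aldol addition followed by oxidation; it sets out from 7 and 11 and comes back at 13. The arylacetaldehyde F1, made from 7 as described above, is added at −78 °C to the dianion of 11. Addition to an aldehyde is faster than proton transfer, and the alkoxide formed does not quench further dianion. This should give the racemic β-hydroxy ketone 6-(5-Ar-4-hydroxy-2-oxopentyl)-2,2-dimethyl-4H-1,3-dioxin-4-one F6, which Dess–Martin periodinane (NaHCO3 buffer, CH2Cl2) would oxidise to 13.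

**Step 10.** Alkylation may not stop cleanly at the symmetric stage: a second alkylation at an already substituted carbon (with loss of aromaticity), O-alkylation and incomplete reaction all compete, and the polyphenoxide is easily oxidised by air.
Fallback: the order of events is reversed; the detour sets out from 16 and comes back at 19. Ring C is closed first with N,N-dimethylformamide dimethyl acetal, through the enaminone 3-(dimethylamino)-2-Ar-1-(2,4,6-trihydroxyphenyl)prop-2-en-1-one F7 (not isolated), to the isoflavone 5,7-dihydroxy-3-Ar-4H-chromen-4-one F8. F8 is then C-prenylated at C6 and C8 with 2 and NaOMe in methanol to give 19. In the chromone only the 7-hydroxyl is readily ionised, and geminal dialkylation would cost the aromaticity of the benzopyranone, so over-alkylation should be less favoured; the price is lower nucleophilicity.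

**Step 12.** Acid may add the phenolic hydroxyls across the neighbouring prenyl double bonds (chroman ring closure at O4'/C3', O7/C6 or C8, O5/C6) at a rate comparable to acetal cleavage.
Fallback: the acetal is exchanged for silicon under buffered, non-protic conditions and the silyl groups are then removed by fluoride; the detour sets out from 19 and comes back at 20. Treatment of 19 with triethylsilyl triflate and 2,2'-bipyridyl (CH2Cl2, 0 °C) should convert the aryl MOM ether directly into a silyl ether and silylate the free phenols, giving the 4',5,7-tris(triethylsilyl) ether of 20 F9 (a partly silylated mixture would serve equally). Bu4NF buffered with acetic acid (THF, 0 °C) then gives 20 without any Brønsted acid strong enough to protonate a prenyl group.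

**Step 1.** Site selectivity may be poor: alkylation at C5 or at oxygen and double alkylation compete with attack at C3, since all are open to the same ambident phenoxide.
Fallback: the prenyl group is delivered by an aromatic Claisen rearrangement that can only reach C3; the detour sets out from 1 and comes back at 4.
- Selective protection of 1 (MOMCl, K2CO3, acetone) would give 2-hydroxy-4-(methoxymethoxy)benzaldehyde F10.
- Etherification of the 2-hydroxyl with 3-chloro-3-methylbut-1-yne (K2CO3, KI, catalytic CuI, DMF, 60 °C) would give 4-(methoxymethoxy)-2-[(2-methylbut-3-yn-2-yl)oxy]benzaldehyde F11.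
- Semi-hydrogenation (H2, Pd/CaCO3 poisoned with Pb(OAc)2, quinoline, EtOAc) would give 4-(methoxymethoxy)-2-[(2-methylbut-3-en-2-yl)oxy]benzaldehyde F12.
- Heating F12 in toluene at 110 to 130 °C should bring about the [3,3] shift to the only free ortho carbon, C3, and give 4.

## Further compounds

F1 | step 9 | 2-[2-methoxy-4-(methoxymethoxy)-3-(3-methylbut-2-en-1-yl)phenyl]acetaldehyde | COc1c(CC=O)ccc(OCOC)c1CC=C(C)C
F2 | step 9 | 1,3,5-tris(prop-2-en-1-yloxy)benzene | C=CCOc1cc(OCC=C)cc(OCC=C)c1
F3 | step 9 | 2-bromo-1,3,5-tris(prop-2-en-1-yloxy)benzene | C=CCOc1cc(OCC=C)c(Br)c(OCC=C)c1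
F4 | step 9 | 2-[2-methoxy-4-(methoxymethoxy)-3-(3-methylbut-2-en-1-yl)phenyl]-1-[2,4,6-tris(prop-2-en-1-yloxy)phenyl]ethan-1-ol (racemic) | COc1c(CC(O)c2c(OCC=C)cc(OCC=C)cc2OCC=C)ccc(OCOC)c1CC=C(C)C
F5 | step 9 | 2-[2-methoxy-4-(methoxymethoxy)-3-(3-methylbut-2-en-1-yl)phenyl]-1-[2,4,6-tris(prop-2-en-1-yloxy)phenyl]ethan-1-one | COc1c(CC(=O)c2c(OCC=C)cc(OCC=C)cc2OCC=C)ccc(OCOC)c1CC=C(C)C
F6 | step 7 | 6-{4-hydroxy-5-[2-methoxy-4-(methoxymethoxy)-3-(3-methylbut-2-en-1-yl)phenyl]-2-oxopentyl}-2,2-dimethyl-4H-1,3-dioxin-4-one (racemic) | COc1c(CC(O)CC(=O)CC2=CC(=O)OC(C)(C)O2)ccc(OCOC)c1CC=C(C)C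
F7 | step 10 | 3-(dimethylamino)-2-[2-methoxy-4-(methoxymethoxy)-3-(3-methylbut-2-en-1-yl)phenyl]-1-(2,4,6-trihydroxyphenyl)prop-2-en-1-one (alkene geometry not controlled, not isolated) | CN(C)C=C(c1ccc(OCOC)c(CC=C(C)C)c1OC)C(=O)c1c(O)cc(O)cc1O
F8 | step 10 | 5,7-dihydroxy-3-[2-methoxy-4-(methoxymethoxy)-3-(3-methylbut-2-en-1-yl)phenyl]-4H-chromen-4-one | COc1c(-c2coc3cc(O)cc(O)c3c2=O)ccc(OCOC)c1CC=C(C)C
F9 | step 12 | 3-{2-methoxy-3-(3-methylbut-2-en-1-yl)-4-[(triethylsilyl)oxy]phenyl}-6,8-bis(3-methylbut-2-en-1-yl)-5,7-bis[(triethylsilyl)oxy]-4H-chromen-4-one | COc1c(-c2coc3c(CC=C(C)C)c(O[Si](CC)(CC)CC)c(CC=C(C)C)c(O[Si](CC)(CC)CC)c3c2=O)ccc(O[Si](CC)(CC)CC)c1CC=C(C)C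
F10 | step 1 | 2-hydroxy-4-(methoxymethoxy)benzaldehyde | O=Cc1ccc(OCOC)cc1O
F11 | step 1 | 4-(methoxymethoxy)-2-[(2-methylbut-3-yn-2-yl)oxy]benzaldehyde | O=Cc1ccc(OCOC)cc1OC(C)(C)C#C
F12 | step 1 | 4-(methoxymethoxy)-2-[(2-methylbut-3-en-2-yl)oxy]benzaldehyde | O=Cc1ccc(OCOC)cc1OC(C)(C)C=C
A1 | alternative 1 | 5-hydroxy-7-(methoxymethoxy)-3-[2-methoxy-4-(methoxymethoxy)-3-(3-methylbut-2-en-1-yl)phenyl]-6,8-bis(3-methylbut-2-en-1-yl)-4H-chromen-4-one | COCOc1ccc(-c2coc3c(CC=C(C)C)c(OCOC)c(CC=C(C)C)c(O)c3c2=O)c(OC)c1CC=C(C)C
A2 | alternative 1 | 5-hydroxy-6,8-diiodo-3-[3-iodo-2-methoxy-4-(methoxymethoxy)phenyl]-7-(methoxymethoxy)-4H-chromen-4-one | COCOc1ccc(-c2coc3c(I)c(OCOC)c(I)c(O)c3c2=O)c(OC)c1I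
A3 | alternative 1 | tributyl(3-methylbut-2-en-1-yl)stannane | CC(C)=CC[Sn](CCCC)(CCCC)CCCC
A4 | alternative 2 | 3-{2-hydroxy-3-(3-methylbut-2-en-1-yl)-4-[(triisopropylsilyl)oxy]phenyl}-5,7-bis(methoxymethoxy)-6,8-bis(3-methylbut-2-en-1-yl)-4H-chromen-4-one | CC(C)=CCc1c(O)c(-c2coc3c(CC=C(C)C)c(OCOC)c(CC=C(C)C)c(OCOC)c3c2=O)ccc1O[Si](C(C)C)(C(C)C)C(C)C
A5 | alternative 2 | (E)-4-[5,7-bis(methoxymethoxy)-6,8-bis(3-methylbut-2-en-1-yl)-4-oxo-4H-chromen-3-yl]-1-diazobut-3-en-2-one | [N-]=[N+]=CC(=O)/C=C/c1coc2c(CC=C(C)C)c(OCOC)c(CC=C(C)C)c(OCOC)c2c1=O
A6 | alternative 2 | triisopropyl[(5-methylhex-4-en-1-yn-1-yl)oxy]silane | CC(C)=CCC#CO[Si](C(C)C)(C(C)C)C(C)C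
A7 | alternative 3 | 1-[2-hydroxy-4,6-bis(methoxymethoxy)-3,5-bis(3-methylbut-2-en-1-yl)phenyl]-2-[2-methoxy-4-(methoxymethoxy)-3-(3-methylbut-2-en-1-yl)phenyl]ethan-1-one | COc1c(CC(=O)c2c(O)c(CC=C(C)C)c(OCOC)c(CC=C(C)C)c2OCOC)ccc(OCOC)c1CC=C(C)C
A8 | alternative 3 | 3,5-bis(methoxymethoxy)-4,6-bis(3-methylbut-2-en-1-yl)-2-(trimethylsilyl)phenyl trifluoromethanesulfonate | C[Si](C)(C)c1c(OCOC)c(CC=C(C)C)c(OCOC)c(CC=C(C)C)c1OS(=O)(=O)C(F)(F)F
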